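**Plan** (labdane numbering of the target is used for all carbon atoms)

1. Side chain cuts: the C15–O acetate; C13–C16 and C14–C15 (carboalumination–hydroxymethylation of a C13≡C14 alkyne made from a C13 aldehyde); C8=C17 (Wittig); C9–C11 (Michael addition to acrolein).
2. The decalin is cut in one step at C6–C7 (aldol condensation) and at C5–C10 (intramolecular Michael addition), then at C9–C10 (Knoevenagel condensation with an acetoacetate that brings C7, C8 and C9).
3. The remaining chain C19–C4(C18)–C3–C2–C1–C10–C20 is 2,6-dimethylcyclohexanone opened at its C19–C10 ring bond (enol ether ozonolysis); C5–C6 come from an allyl group placed on C4 by asymmetric allylation.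
4. Enabling feature: in ring B, C6 and C8 stand 1,5 to each other across C5–C10–C9. With C6 as an aldehyde and C8 as the acetoacetate ketone, C5 (enamine carbon) and C10 (β-carbon of the C9=C10 acceptor, carrying C20) are a donor–acceptor pair, and C7/C6 are an aldol pair.
5. Forward order: acyclic chain, then ring A (C5–C10) and ring B (C6–C7) in one flask, then the C9 side chain, C17, C13–C16 and the acetate.
6. Stereochemistry: C4 from the Pd-catalysed allylation; C5 and C10 relayed from C4 in the chair-like ring A closure; C9 by equilibration next to the C8 ketone; 13E from syn-carboalumination.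

Key step: step 8

Assumption: the (S)-configured tert-butyl-PHOX ligand is taken to allylate the 2,6-dimethyl enolate in the same sense as the parent 2-methylcyclohexanone enolate, giving (2S)-4; the enantiomeric ligand would be used otherwise.

**Route**

Step 1
Reactants: 1 2,6-dimethylcyclohexan-1-one (cis/trans mixture); 2 allyl chloroformate
Product: 3 allyl 2,6-dimethylcyclohex-1-en-1-yl carbonate
Conditions: LiN(SiMe3)2, TMEDA, THF, −78 to 0 °C; then allyl chloroformate, −78 °C to rt
Reagents that add atoms: allyl chloroformate (2), C=CCOC(=O)Cl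
Why: The only possible enolate is the tetrasubstituted one, and with TMEDA it should be acylated on oxygen (enol carbonate formation).

Step 2
Reactants: 3 allyl 2,6-dimethylcyclohex-1-en-1-yl carbonate
Product: 4 (2S)-2-allyl-2,6-dimethylcyclohexan-1-one
Conditions: Pd2(dba)3 (2.5 mol %), (S)-t-BuPHOX [(S)-4-tert-butyl-2-(2-diphenylphosphanylphenyl)-4,5-dihydrooxazole, 6 mol %], THF, 25 °C
Reagents that add atoms: none
Why: Palladium-catalysed decarboxylative asymmetric allylic alkylation: zerovalent palladium ionises the allyl carbonate, CO2 is lost, and the ligand should control which face of the enolate is allylated, setting the quaternary centre (future C4); the C6 centre is an irrelevant mixture that is flattened in step 3.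

Step 3
Reactants: 4 (2S)-2-allyl-2,6-dimethylcyclohexan-1-one; 5 chlorotrimethylsilane
Product: 6 {[(6S)-6-allyl-2,6-dimethylcyclohex-1-en-1-yl]oxy}trimethylsilane
Conditions: LiN(i-Pr)2, THF, −78 to 0 °C; Me3SiCl, −78 °C to rt
Reagents that add atoms: chlorotrimethylsilane (5), C[Si](C)(C)Cl
Why: The ketone has a single α-hydrogen (at the methyl-bearing carbon, future C10), so enolisation and O-silylation should give one tetrasubstituted silyl enol ether.

Step 4
Reactants: 6 {[(6S)-6-allyl-2,6-dimethylcyclohex-1-en-1-yl]oxy}trimethylsilane; 7 ozone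
Product: 9 (2S)-2-allyl-2-methyl-6-oxoheptanoic acid, via trimethylsilyl ester 8 (not isolated)
Conditions: O3 (1.0 equiv, Sudan Red 7B end point), CH2Cl2, −78 °C; Me2S; then H2O/THF
Reagents that add atoms: ozone (7), [O-][O+]=O
Why: Ozonolysis of the electron-rich tetrasubstituted enol ether should be much faster than attack on the monosubstituted allyl alkene; it cleaves the C19–C10 ring bond to give the C10 methyl ketone and the C19 silyl ester, which hydrolyses on work-up, with the quaternary centre untouched.

Step 5
Reactants: 9 (2S)-2-allyl-2-methyl-6-oxoheptanoic acid; 10 iodomethane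
Product: 11 methyl (2S)-2-allyl-2-methyl-6-oxoheptanoate
Conditions: MeI, K2CO3, DMF, rt
Reagents that add atoms: iodomethane (10), CI
Why: O-Alkylation of the carboxylate is insensitive to the hindrance at the carbonyl, and K2CO3 should not enolise the ketone.

Step 6
Reactants: 11 methyl (2S)-2-allyl-2-methyl-6-oxoheptanoate; 12 benzyl acetoacetate
Product: 13 1-benzyl 8-methyl (7S)-2-acetyl-7-allyl-3,7-dimethyloct-2-enedioate
Conditions: TiCl4, pyridine, THF, 0 °C to rt
Reagents that add atoms: benzyl acetoacetate (12), CC(=O)CC(=O)OCc1ccccc1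
Why: TiCl4/pyridine Knoevenagel condensation of the methyl ketone forms the C9=C10 alkylidene acetoacetate; alkene geometry and any partial deconjugation do not matter because all isomers equilibrate under the conditions of step 8.

Step 7
Reactants: 13 1-benzyl 8-methyl (7S)-2-acetyl-7-allyl-3,7-dimethyloct-2-enedioate; 14 sodium periodate
Product: 16 1-benzyl 8-methyl (7S)-2-acetyl-3,7-dimethyl-7-(2-oxoethyl)oct-2-enedioate, via vicinal diol 15 (not isolated)
Conditions: OsO4 (2 mol %), NaIO4, 2,6-lutidine, dioxane/H2O, rt
Reagents that add atoms: sodium periodate (14), [Na+].[O-]I(=O)(=O)=O; osmium tetroxide (catalytic oxygen carrier), O=[Os](=O)(=O)=O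
Why: Lemieux–Johnson oxidation: OsO4 should dihydroxylate only the terminal allyl alkene, and periodate cleaves the diol to the C6 aldehyde, while the electron-poor tetrasubstituted alkene is left alone.

Step 8
Reactants: 16 1-benzyl 8-methyl (7S)-2-acetyl-3,7-dimethyl-7-(2-oxoethyl)oct-2-enedioate
Product: 18 5-benzyl 1-methyl (1S,4aS,5R,8aR)-1,4a-dimethyl-6-oxo-1,2,3,4,4a,5,6,8a-octahydronaphthalene-1,5-dicarboxylate, via monocyclic keto aldehyde 17 (not isolated)
Conditions: pyrrolidine (0.3 equiv), AcOH (0.3 equiv), toluene (0.02 M), rt to 70 °C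
Reagents that add atoms: none
Why: Pyrrolidine converts the aldehyde into its enamine, whose carbon C5 adds intramolecularly to C10, the β-carbon of the alkylidene acetoacetate, closing ring A through the C5–C10 bond to give keto aldehyde 17; the acetyl methyl group C7 then condenses with the C6 iminium or aldehyde to close ring B as cyclohexenone 18. The closest known reaction type is the amine-catalysed Michael–aldol condensation annulation (Robinson type), here run with donor and acceptor in one chain so that both rings arise from an acyclic precursor. Ring A closes in the 6-(enolexo)-exo-trig mode and ring B in the 6-(enolendo)-exo-trig mode. C10 is set in a chair-like transition state for ring A in which the bulky C9 carbon with its two acyl groups lies equatorial and C20 axial, and in which the C19 ester and not the C18 methyl group takes the axial site at C4, because a syn-diaxial methyl/ester contact costs less than a methyl/methyl contact; this places C20 cis to C19 as in the target. C5 follows from the equatorial position of the enamine carbon C6 (H5 axial, trans to C20), and as a centre α to C6 and later γ to the enone it can also equilibrate to the more stable trans ring fusion. The step needs diastereoface selectivity at C10 relative to the fixed centre C4, secured by the size difference between C9 and methyl and by the small axial demand of the ester, and chemoselectivity among the carbonyl groups, secured because the ketone was consumed in step 6 before the aldehyde was set free in step 7, so that no other carbonyl pairing can close an unstrained ring.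

Step 9
Reactants: 18 5-benzyl 1-methyl (1S,4aS,5R,8aR)-1,4a-dimethyl-6-oxo-1,2,3,4,4a,5,6,8a-octahydronaphthalene-1,5-dicarboxylate; 19 acrolein
Product: 20 5-benzyl 1-methyl (1S,4aS,5R,8aR)-1,4a-dimethyl-6-oxo-5-(3-oxopropyl)-1,2,3,4,4a,5,6,8a-octahydronaphthalene-1,5-dicarboxylate
Conditions: acrolein, DBU (0.1 equiv), MeCN, −20 to 0 °C
Reagents that add atoms: acrolein (19), C=CC=O
Why: Base-catalysed Michael addition of the β-keto ester carbon C9 to acrolein installs C11–C13; the electrophile should enter anti to the axial C20 methyl group, but the configuration at C9 is of no consequence because it is re-set in step 10.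

Step 10
Reactants: 20 5-benzyl 1-methyl (1S,4aS,5R,8aR)-1,4a-dimethyl-6-oxo-5-(3-oxopropyl)-1,2,3,4,4a,5,6,8a-octahydronaphthalene-1,5-dicarboxylate
Product: 22 methyl (1S,4aS,5R,8aR)-1,4a-dimethyl-6-oxo-5-(3-oxopropyl)decahydronaphthalene-1-carboxylate, via β-keto acid 21 (not isolated)
Conditions: H2 (1 atm), 10% Pd/C, EtOAc, rt; then 50 °C
Reagents that add atoms: none
Why: Hydrogenation saturates C6=C7 and hydrogenolyses the benzyl ester, and β-keto acid 21 should lose CO2 on warming; C9 then carries H and the side chain, which settles in the equatorial position by enolisation (completed under the base of step 11), while the aliphatic aldehyde and the hindered methyl ester should survive.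

Step 11
Reactants: 22 methyl (1S,4aS,5R,8aR)-1,4a-dimethyl-6-oxo-5-(3-oxopropyl)decahydronaphthalene-1-carboxylate; 23 dimethyl (1-diazo-2-oxopropyl)phosphonate
Product: 24 methyl (1S,4aS,5R,8aR)-5-(but-3-yn-1-yl)-1,4a-dimethyl-6-oxodecahydronaphthalene-1-carboxylate
Conditions: K2CO3, MeOH, 0 °C to rt
Reagents that add atoms: dimethyl (1-diazo-2-oxopropyl)phosphonate (23), CC(=O)C(=[N+]=[N-])P(=O)(OC)OC
Why: Ohira–Bestmann homologation converts the C13 aldehyde into the terminal alkyne C13≡C14; the hindered C8 ketone should not react, and the mild base equilibrates C9 to the equatorial epimer.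

Step 12
Reactants: 24 methyl (1S,4aS,5R,8aR)-5-(but-3-yn-1-yl)-1,4a-dimethyl-6-oxodecahydronaphthalene-1-carboxylate; 25 methyltriphenylphosphonium bromide
Product: 26 methyl (1S,4aR,5S,8aR)-5-(but-3-yn-1-yl)-1,4a-dimethyl-6-methylidenedecahydronaphthalene-1-carboxylate
Conditions: Ph3PCH3Br, KOt-Bu, toluene, 90 °C
Reagents that add atoms: methyltriphenylphosphonium bromide (25), C[P+](c1ccccc1)(c1ccccc1)c1ccccc1.[Br-]
Why: Wittig methylenation of the hindered C8 ketone installs C17; the ylide (kept free of excess alkoxide) should tolerate the terminal alkyne and the shielded ester, and C9 stays in its thermodynamic equatorial configuration.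

Step 13
Reactants: 26 methyl (1S,4aR,5S,8aR)-5-(but-3-yn-1-yl)-1,4a-dimethyl-6-methylidenedecahydronaphthalene-1-carboxylate; 27 trimethylaluminium; 28 formaldehyde (as paraformaldehyde)
Product: 30 methyl isocupressate, via alkenylalane 29 (not isolated)
Conditions: AlMe3, Cp2ZrCl2 (0.2 equiv), CH2Cl2, 0 °C to rt; then n-BuLi, THF, −78 °C; (CH2O)n, −78 °C to rt; aqueous work-up
Reagents that add atoms: trimethylaluminium (27), C[Al](C)C; formaldehyde as paraformaldehyde (28), C=O
Why: Zirconium-catalysed carboalumination (Negishi) adds methyl to C13 and aluminium to C14 in a syn fashion, and the derived alanate is hydroxymethylated with retention, so the 13E geometry is fixed by the mechanism; the 1,1-disubstituted C8=C17 alkene and the shielded ester should be inert.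

Step 14
Reactants: 30 methyl isocupressate
Product: 31 isocupressic acid
Conditions: n-PrSLi, HMPA, rt; then dilute HCl
Reagents that add atoms: none
Why: The thiolate removes the ester methyl group by SN2 attack at carbon, which does not depend on access to the shielded axial C19 carbonyl and leaves the alkenes and the allylic alcohol alone.

Step 15
Reactants: 31 isocupressic acid; 32 acetic anhydride
Product: 33 15-acetoxyisocupressic acid
Conditions: Ac2O, pyridine, DMAP (cat.), CH2Cl2, 0 °C; aqueous NaHCO3 work-up
Reagents that add atoms: acetic anhydride (32), CC(=O)OC(C)=O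
Why: The primary allylic alcohol is acetylated, while the hindered tertiary acid can at most form a mixed anhydride that hydrolyses on aqueous work-up.

**Compound list**

1 | 2,6-dimethylcyclohexan-1-one (cis/trans mixture) | CC1CCCC(C)C1=O | starting material
2 | allyl chloroformate | C=CCOC(=O)Cl | starting material
3 | allyl 2,6-dimethylcyclohex-1-en-1-yl carbonate (racemic) | C=CCOC(=O)OC1=C(C)CCCC1C | intermediate
4 | (2S)-2-allyl-2,6-dimethylcyclohexan-1-one (both C6 epimers) | CC1CCC[C@](CC=C)(C)C1=O | intermediate
5 | chlorotrimethylsilane | C[Si](C)(C)Cl | starting material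
6 | {[(6S)-6-allyl-2,6-dimethylcyclohex-1-en-1-yl]oxy}trimethylsilane | CC1=C(O[Si](C)(C)C)[C@@](CC=C)(C)CCC1 | intermediate
7 | ozone | [O-][O+]=O | starting material
8 | trimethylsilyl (2S)-2-allyl-2-methyl-6-oxoheptanoate (not isolated) | CC(=O)CCC[C@](CC=C)(C)C(=O)O[Si](C)(C)C | intermediate
9 | (2S)-2-allyl-2-methyl-6-oxoheptanoic acid | CC(=O)CCC[C@](CC=C)(C)C(=O)O | intermediate
10 | iodomethane | CI | starting material
11 | methyl (2S)-2-allyl-2-methyl-6-oxoheptanoate | CC(=O)CCC[C@](CC=C)(C)C(=O)OC | intermediate
12 | benzyl acetoacetate | CC(=O)CC(=O)OCc1ccccc1 | starting material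
13 | 1-benzyl 8-methyl (7S)-2-acetyl-7-allyl-3,7-dimethyloct-2-enedioate (E/Z mixture) | CC(=O)C(C(=O)OCc1ccccc1)=C(C)CCC[C@](CC=C)(C)C(=O)OC | intermediate
14 | sodium periodate | [Na+].[O-]I(=O)(=O)=O | starting material
15 | 1-benzyl 8-methyl (7S)-2-acetyl-7-(2,3-dihydroxypropyl)-3,7-dimethyloct-2-enedioate (not isolated; carbinol epimers) | CC(=O)C(C(=O)OCc1ccccc1)=C(C)CCC[C@](CC(O)CO)(C)C(=O)OC | intermediate
16 | 1-benzyl 8-methyl (7S)-2-acetyl-3,7-dimethyl-7-(2-oxoethyl)oct-2-enedioate | CC(=O)C(C(=O)OCc1ccccc1)=C(C)CCC[C@](CC=O)(C)C(=O)OC | intermediate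
17 | methyl (1S,2R,3S)-3-[1-(benzyloxy)-1,3-dioxobutan-2-yl]-2-formyl-1,3-dimethylcyclohexane-1-carboxylate (not isolated; side-chain CH epimers) | O=C[C@@H]1[C@](C)(CCC[C@]1(C)C(=O)OC)C(C(C)=O)C(=O)OCc2ccccc2 | intermediate
18 | 5-benzyl 1-methyl (1S,4aS,5R,8aR)-1,4a-dimethyl-6-oxo-1,2,3,4,4a,5,6,8a-octahydronaphthalene-1,5-dicarboxylate (C5 of this name epimerisable, drawn with the equatorial ester) | O=C1C=C[C@@H]2[C@](C)(CCC[C@]2(C)C(=O)OC)[C@H]1C(=O)OCc3ccccc3 | intermediate
19 | acrolein | C=CC=O | starting material
20 | 5-benzyl 1-methyl (1S,4aS,5R,8aR)-1,4a-dimethyl-6-oxo-5-(3-oxopropyl)-1,2,3,4,4a,5,6,8a-octahydronaphthalene-1,5-dicarboxylate | O=C1C=C[C@@H]2[C@](C)(CCC[C@]2(C)C(=O)OC)[C@@]1(CCC=O)C(=O)OCc3ccccc3 | intermediate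
21 | (1R,4aR,5S,8aS)-5-(methoxycarbonyl)-5,8a-dimethyl-2-oxo-1-(3-oxopropyl)decahydronaphthalene-1-carboxylic acid (not isolated) | O=C1CC[C@@H]2[C@](C)(CCC[C@]2(C)C(=O)OC)[C@@]1(CCC=O)C(=O)O | intermediate
22 | methyl (1S,4aS,5R,8aR)-1,4a-dimethyl-6-oxo-5-(3-oxopropyl)decahydronaphthalene-1-carboxylate | O=C1CC[C@@H]2[C@](C)(CCC[C@]2(C)C(=O)OC)[C@H]1CCC=O | intermediate
23 | dimethyl (1-diazo-2-oxopropyl)phosphonate | CC(=O)C(=[N+]=[N-])P(=O)(OC)OC | starting material
24 | methyl (1S,4aS,5R,8aR)-5-(but-3-yn-1-yl)-1,4a-dimethyl-6-oxodecahydronaphthalene-1-carboxylate | O=C1CC[C@@H]2[C@](C)(CCC[C@]2(C)C(=O)OC)[C@H]1CCC#C | intermediate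
25 | methyltriphenylphosphonium bromide | C[P+](c1ccccc1)(c1ccccc1)c1ccccc1.[Br-] | starting material
26 | methyl (1S,4aR,5S,8aR)-5-(but-3-yn-1-yl)-1,4a-dimethyl-6-methylidenedecahydronaphthalene-1-carboxylate | C=C1CC[C@@H]2[C@](C)(CCC[C@]2(C)C(=O)OC)[C@H]1CCC#C | intermediate
27 | trimethylaluminium | C[Al](C)C | starting material
28 | formaldehyde (used as paraformaldehyde) | C=O | starting material
29 | methyl (1S,4aR,5S,8aR)-5-[(3E)-4-(dimethylalumanyl)-3-methylbut-3-en-1-yl]-1,4a-dimethyl-6-methylidenedecahydronaphthalene-1-carboxylate (not isolated) | C=C1CC[C@@H]2[C@](C)(CCC[C@]2(C)C(=O)OC)[C@H]1CC/C(C)=C/[Al](C)C | intermediate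
30 | methyl isocupressate, methyl (1S,4aR,5S,8aR)-5-[(3E)-5-hydroxy-3-methylpent-3-en-1-yl]-1,4a-dimethyl-6-methylidenedecahydronaphthalene-1-carboxylate | C=C1CC[C@@H]2[C@](C)(CCC[C@]2(C)C(=O)OC)[C@H]1CC/C(C)=C/CO | intermediate
31 | isocupressic acid, (1S,4aR,5S,8aR)-5-[(3E)-5-hydroxy-3-methylpent-3-en-1-yl]-1,4a-dimethyl-6-methylidenedecahydronaphthalene-1-carboxylic acid | C=C1CC[C@@H]2[C@](C)(CCC[C@]2(C)C(=O)O)[C@H]1CC/C(C)=C/CO | intermediate
32 | acetic anhydride | CC(=O)OC(C)=O | starting material
33 | 15-acetoxyisocupressic acid, (1S,4aR,5S,8aR)-5-[(3E)-5-acetoxy-3-methylpent-3-en-1-yl]-1,4a-dimethyl-6-methylidenedecahydronaphthalene-1-carboxylic acid | C=C1CC[C@@H]2[C@](C)(CCC[C@]2(C)C(=O)O)[C@H]1CC/C(C)=C/COC(C)=O | target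

**Step count and risks**

Total step count: 15. Longest linear sequence: 15 steps (the route is fully linear from 1).

Steps most likely to fail:

1. Step 8. The ring A closure may show poor facial selectivity at C10 (C20 entering cis to C18), or the amine may only deconjugate the alkylidene acetoacetate, with the Michael addition reverting before the condensation follows. The fallback sets out from 16. The aldehyde is O-silylated selectively (t-BuMe2SiOTf, Et3N, CH2Cl2, −78 °C) to give silyl enol ether F1. TiCl4 in CH2Cl2 at −78 °C then effects an intramolecular Mukaiyama–Michael addition onto the Lewis acid–bound acceptor, an irreversible, kinetically controlled C5–C10 closure through the same chair. This delivers keto aldehyde 17 as an isolated compound, where the route is rejoined; piperidinium acetate in warm toluene then closes ring B to 18.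

2. Step 9. Bond formation at C9, which is flanked by the quaternary C10, may be too slow, so that acrolein oligomerises or the adduct reverts. The fallback sets out from 18. Tsuji–Trost allylation (allyl methyl carbonate, Pd(PPh3)4, THF) uses a small, irreversible allylpalladium electrophile and gives the C9-allyl keto diester F2. An aldehyde-selective Wacker oxidation of its terminal alkene (PdCl2(PhCN)2, CuCl2, AgNO2, t-BuOH/MeNO2, O2) then gives 20, where the route is rejoined.

3. Step 4. Ozone may also attack the allyl group (over-oxidation), which would destroy the later C5–C6 unit. The fallback sets out from 6. Rubottom oxidation (m-CPBA, NaHCO3, CH2Cl2, 0 °C; then dilute HCl/THF), in which the peracid should attack only the enol ether, gives the α-hydroxy ketone F3. Cleavage of this α-ketol with H5IO6 in aqueous THF gives keto acid 9, where the route is rejoined.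

**Further compounds**

F1 | step 8 | 1-benzyl 8-methyl (7S)-2-acetyl-7-(2-{[tert-butyl(dimethyl)silyl]oxy}ethenyl)-3,7-dimethyloct-2-enedioate | CC(=O)C(C(=O)OCc1ccccc1)=C(C)CCC[C@](C=CO[Si](C)(C)C(C)(C)C)(C)C(=O)OC
F2 | step 9 | 5-benzyl 1-methyl (1S,4aS,5R,8aR)-5-allyl-1,4a-dimethyl-6-oxo-1,2,3,4,4a,5,6,8a-octahydronaphthalene-1,5-dicarboxylate | O=C1C=C[C@@H]2[C@](C)(CCC[C@]2(C)C(=O)OC)[C@@]1(CC=C)C(=O)OCc3ccccc3
F3 | step 4 | (2S)-2-allyl-6-hydroxy-2,6-dimethylcyclohexan-1-one (C6 epimers) | CC1(O)CCC[C@](CC=C)(C)C1=O
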